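Read the late substrate readings first: conversion is what they leave out of the charge.

| flask | substrate | remark | time |
|---|---|---|---|
| gamma | 14 mM | run made earlier |  |
| epsilon | 22 mM | run made earlier |  |
| flask | 10 mM |  | 12 d |

| run | time / d | substrate / % | target / % | isomer of the product B / % |
|---|---|---|---|---|
| gamma | 0.833 | 16.7 | 15.0 | 21.5 |
| gamma | 1.67 | 15.5 | 14.5 | 28.2 |
| gamma | 2.50 | 15.9 | 13.5 | 31.2 |
| gamma | 5.00 | 14.9 | 12.7 | 33.5 |
| gamma | 10.0 | 14.7 | 14.0 | 32.7 |
| epsilon | 0.833 | 16.3 | 15.6 | 20.7 |
| epsilon | 1.67 | 15.3 | 12.8 | 28.2 |
| epsilon | 2.50 | 13.8 | 14.1 | 32.2 |
| epsilon | 5.00 | 14.6 | 14.0 | 32.5 |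
| epsilon | 10.0 | 13.7 | 13.4 | 33.2 |

(standard deviation of a reading: 0.5 percentage points)

1. the state of affairs at 12 d: stopped, and by what, or still going (all of the substrate has reacted / forward and back rates have come level / it is still moving)
2. conversion of substrate at 12 d
3. amount of target at 12 d, in percent of the substrate charged
4. amount of isomer of the product B at 12 d, in percent of the substrate charged

- steps thought possible: substrate <-> target; substrate <-> dormant form; target <-> isomer of the product B; isomer of the product A <-> substrate; target <-> isomer of the product A
- what has gone from substrate into another species counts as reacted, even if it can come back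
- the reaction counts as stopped when no species that holds the substrate changes by six tenths of a point or more over the second half of the time

From 5.00 d to 10.0 d, isomer of the product B falls by 0.8 percentage points in the gamma run and rises by 0.7 points in the epsilon run. Isomer of the product B thus shows no common drift, and the late substrate readings at 14 mM and 22 mM span 1.2 points. The substrate readings at those times are taken as plateau readings, although substrate falls by 0.9 points in the epsilon run. My reckoning brackets the conversion. The flask, at 10 mM, lies below both charges, and 12 d lies past the last reading, so the bracket is an extension.

Bound from above, lowest plateau reading: conversion ≤ 86.3 %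

Bound from below, highest plateau reading: conversion ≥ 85.1 %

Tightened: s∞ = 14.5 %, the plateau remainder (equilibrium share): the mean of the 4 plateau readings, the share of the charge still substrate once forward and back rates have come level.

Its standard error: 0.25 points

Conversion = 100 % − s∞, between 85.3 % and 85.8 %

The forecast says forward and back rates have come level, with conversion 85.6 %, target 13.6 % and isomer of the product B 33 %. Its ground: “the network behaves as first order”. Its conversion lies 0.075 points from the middle of the band, less than one standard error. Forecast and band rest on the same readings, so this is no check.

The flask gives forward and back rates have come level, with conversion 85.6 %, target 13.3 % and isomer of the product B 33.2 %.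

    substrate ⇌ target (K = 0.920, k = 0.00670 min⁻¹)
    substrate ⇌ dormant form (K = 0.970, k = 0.0190 min⁻¹)
    target ⇌ isomer of the product B (K = 2.50, k = 0.00150 min⁻¹)
    isomer of the product A ⇌ substrate (k = 9.10 × 10⁻⁴ min⁻¹)
    target ⇌ isomer of the product A (K = 1.90, k = 0.00370 min⁻¹)

In the flask, by forward rates, substrate left faster into the dormant form than into target, with half-lives of 0.61 h against 0.072 d, and substrate stood at 18.5 % by 0.600 d. Isomer of the product B then rose from target to 31.2 % at 2.40 d and 33.1 % at 6.00 d. With s∞ at 14.5 %, the flask's conversion lies 0.062 points from the middle of the band, less than one standard error. The neighbour flask with 25 mM of substrate also lies less than one standard error from that middle at 12.0 d, with conversion 85.6 %.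

(Readings and results were generated by integration with constants of no real substance, and the scatter is random.)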